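**Plan**

Numbering is fusicoccane-type: ring A = C2–C6 (C3 carries OH and CH2OMe), ring C = C10–C14, nine-membered ring = C1, C2, C6–C12. The enabling feature is C8(OH)–C7(CH3)–C6(H)–C2=C1. At the C8-ketone level this is a γ,δ-unsaturated ketone, a Claisen retron. C6–C7 is therefore cut first, back to the allyl vinyl ether C6=C2–C1–O–C8(=C7H–CH3), held in a temporary seven-membered ring (O, C1, C12, C11, C10, C9, C8).
That ring spans C12/C10 of ring C (bicyclo[4.2.1]), where C10=C14 would be trans in an eight-membered ring. The bridgehead enone C13(=O)–C14=C10 is therefore carried as its Stork–Danheiser adduct C10(OSiMe3)–C14=C13(OMe) and released only in the bicyclo[6.2.1] product.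
Further cuts: C8=C7 (lactone ethylidenation), C9–C10 (intramolecular acetate aldol), C1–C2 (Nozaki–Hiyama–Kishi), C12–C1 (vinyl addition and cleavage). Ring C itself comes from 5-methylhexan-3-one and diethyl oxalate.
Forward order: ring C (steps 1–6) and ring A (7–12) are made separately and joined (13). They are then bridged by the lactone and enol ether (14–16), ring-expanded to the nine-membered ring (17), reduced and unmasked (18–19).
Stereochemistry: C11 comes from a catalytic asymmetric hydroxylation and C3 from a Sharpless epoxidation. C12 (chelation), C1 (Felkin–Anh) and the temporary C10 (tether) are relayed from C11. C1 is then transferred to C6, C7 and the C1=C2 geometry in one event, and C7 directs the C8 reduction.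

Key step: step 17

Assumption: the sense of induction of the nickel–DBFOX catalyst on trione 3 is not known. The ligand enantiomer that gives (R)-4 is meant (both are available).

**Step 1**
Reactants: 1 5-methylhexan-3-one; 2 diethyl oxalate
Product: 3 3-methyl-5-(propan-2-yl)cyclopentane-1,2,4-trione (enolised)
Conditions: NaOEt (2.2 equiv), EtOH, reflux; aq HCl
Reagents that add atoms: none
Why: Double Claisen condensation of the two α-methylene groups of the ketone with the two ester groups of the oxalate, the classical entry to 3,5-dialkylcyclopentane-1,2,4-triones, delivers all five ring-C carbons (C10–C14) with the C11 methyl and C14 isopropyl groups in place; the two CH centres are enolised and carry no stereochemical information.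

**Step 2**
Reactants: 3 trione
Product: 4 (2R)-2,4-dihydroxy-2-methyl-5-(propan-2-yl)cyclopent-4-ene-1,3-dione
Conditions: Ni(ClO4)2·6H2O (10 mol %), DBFOX/Ph (11 mol %, the enantiomer that furnishes (R)-4), 2-(phenylsulfonyl)-3-phenyloxaziridine (1.0 equiv), 4 Å MS, CH2Cl2, 0 °C
Reagents that add atoms: 2-(phenylsulfonyl)-3-phenyloxaziridine, O=S(=O)(c1ccccc1)N1OC1c1ccccc1
Why: Chiral-Lewis-acid-catalysed enantioselective α-hydroxylation of a β-dicarbonyl compound with a Davis N-sulfonyloxaziridine, in which the nickel-bound 1,3-diketonate should react at the methyl-bearing C11 rather than at the isopropyl-shielded C14 and the C2-symmetric ligand blocks one face, setting C11 as R; the product can re-enolise only on the C13/C14 side.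

**Step 3**
Reactants: 4 hydroxy-trione enol
Product: 5 (2R)-2-hydroxy-4-methoxy-2-methyl-5-(propan-2-yl)cyclopent-4-ene-1,3-dione
Conditions: TMSCHN2 (1.1 equiv), toluene–MeOH 4:1, 0 °C
Reagents that add atoms: (trimethylsilyl)diazomethane, C[Si](C)(C)C=[N+]=[N-]
Why: O-Methylation of a vinylogous acid with a diazoalkane touches only the acidic enol OH and should give the cross-conjugated 2-methoxy-2-ene-1,4-dione rather than the 1,2-dione isomer, which fixes C13 as the masked ketone and leaves C12=O and C10=O differentiated.

**Step 4**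
Reactants: 5 methoxy-enedione
Product: 6 (4S,5S)-4-ethenyl-4,5-dihydroxy-3-methoxy-5-methyl-2-(propan-2-yl)cyclopent-2-en-1-one (trans-diol)
Conditions: CH2=CHMgBr (2.5 equiv), THF, −78 °C; aq NH4Cl
Reagents that add atoms: vinylmagnesium bromide, C=C[Mg]Br
Why: Grignard 1,2-addition in which C12=O is the more electrophilic and less hindered carbonyl (C10=O is the vinylogous-ester carbonyl next to the isopropyl group), and in the magnesium chelate of the C11 alkoxide with C12=O (Cram chelate) the C11 methyl covers one face, so vinyl enters anti to it and the C12 OH ends trans to the C11 OH.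

**Step 5**
Reactants: 6 trans-diol
Product: 7 bis(triethylsilyl) ether of 6
Conditions: TESOTf (3 equiv), 2,6-lutidine, CH2Cl2, 0 °C → rt
Reagents that add atoms: triethylsilyl triflate, CC[Si](CC)(CC)OS(=O)(=O)C(F)(F)F
Why: Silyl triflate/lutidine silylation is the standard way to cap hindered tertiary alcohols (a trans-diol on a cyclopentane cannot be tied into a cyclic acetal), and no stereocentre is touched.

**Step 6**
Reactants: 7 vinyl compound
Product: 8 C1 aldehyde (1,5-bis(triethylsilyloxy)-2-methoxy-5-methyl-4-oxo-3-(propan-2-yl)cyclopent-2-ene-1-carbaldehyde, configuration as in 6)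
Conditions: OsO4 (3 mol %), NaIO4 (4 equiv), 2,6-lutidine, dioxane–H2O 3:1, rt
Reagents that add atoms: osmium tetroxide (catalytic oxygen carrier), O=[Os](=O)(=O)=O; sodium periodate, [Na+].[O-]I(=O)(=O)=O
Why: Lemieux–Johnson cleavage, in which osmylation selects the monosubstituted vinyl group over the tetrasubstituted push–pull C13=C14 bond and periodate cleaves the diol to the aldehyde without touching C12.

**Step 7**
Reactants: 9 cyclopent-1-en-1-ylmethanol
Product: 10 [(1S,5S)-6-oxabicyclo[3.1.0]hexan-1-yl]methanol
Conditions: Ti(OiPr)4 (10 mol %), L-(+)-DET (12 mol %), t-BuOOH, 4 Å MS, CH2Cl2, −20 °C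
Reagents that add atoms: tert-butyl hydroperoxide, CC(C)(C)OO
Why: Sharpless asymmetric epoxidation of a primary allylic alcohol, in which L-(+)-DET, the tartrate that turns (E)-hex-2-en-1-ol into its (2S,3S)-epoxide, should deliver oxygen to the corresponding face and so set the C3–O bond of the target (the C2 centre is removed later).

**Step 8**
Reactants: 10 epoxy alcohol
Product: 11 (1S,5S)-1-(methoxymethyl)-6-oxabicyclo[3.1.0]hexane
Conditions: NaH, MeI, THF, 0 °C → rt
Reagents that add atoms: iodomethane, CI
Why: Williamson etherification of the primary alkoxide installs the methyl ether of the target, and no Payne migration can change C3 because methylation is fast and the epoxide is trisubstituted.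

**Step 9**
Reactants: 11 epoxy ether
Product: 12 (1S,2R)-1-(methoxymethyl)cyclopentane-1,2-diol (trans)
Conditions: KOH, DMSO–H2O 4:1, 100 °C
Reagents that add atoms: water, O
Why: Basic epoxide hydrolysis is an SN2 opening at the less substituted carbon C2 with inversion, so the C3–O bond and its configuration stay untouched.

**Step 10**
Reactants: 12 trans-diol
Product: 13 (2S)-2-hydroxy-2-(methoxymethyl)cyclopentan-1-one
Conditions: Dess–Martin periodinane, CH2Cl2, rt
Reagents that add atoms: none
Why: Dess–Martin oxidation takes only the secondary alcohol to the ketone, without glycol cleavage, and erases the auxiliary C2 centre.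

**Step 11**
Reactants: 13 hydroxy ketone
Product: 14 (2S)-2-(methoxymethyl)-2-(triethylsilyloxy)cyclopentan-1-one
Conditions: TESOTf, 2,6-lutidine, CH2Cl2, −78 → 0 °C
Reagents that add atoms: triethylsilyl triflate, CC[Si](CC)(CC)OS(=O)(=O)C(F)(F)F
Why: Routine silylation of the tertiary alcohol, needed so that the later enolate, organochromium and titanium steps meet no free OH.

**Step 12**
Reactants: 14 silyloxy ketone
Product: 15 (5S)-5-(methoxymethyl)-5-(triethylsilyloxy)cyclopent-1-en-1-yl triflate
Conditions: KHMDS, THF, −78 °C; PhNTf2, −78 → 0 °C; aq NH4Cl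
Reagents that add atoms: N-phenylbis(trifluoromethanesulfonimide), O=S(=O)(N(c1ccccc1)S(=O)(=O)C(F)(F)F)C(F)(F)F
Why: Enol triflate formation is regiospecific because C3 is quaternary and only C6 carries α-hydrogens, which places the C2=C6 double bond and the C2 handle exactly where the Claisen precursor needs them.

**Step 13**
Reactants: 8 aldehyde; 15 alkenyl triflate
Product: 16 (1S)-allylic alcohol C12–C1H(OH)–C2(=C6)
Conditions: CrCl2 (6 equiv), NiCl2 (2 mol %), DMF, rt
Reagents that add atoms: none
Why: Nozaki–Hiyama–Kishi coupling joins hindered partners and adds to the aldehyde only (the C10 vinylogous-ester carbonyl is inert to organochromium), and a polar Felkin–Anh approach (C12–OSiEt3 anti to the nucleophile, the flat sp2 C13 beside its trajectory, the quaternary C11 next to the carbonyl oxygen) should give 1S.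

**Step 14**
Reactants: 16 allylic alcohol
Product: 17 C1 acetate
Conditions: Ac2O, DMAP, Et3N, CH2Cl2, rt
Reagents that add atoms: acetic anhydride, CC(=O)OC(C)=O
Why: DMAP-catalysed acylation of the only free hydroxyl brings in C8 and C9 already tethered to the C1 oxygen.

**Step 15**
Reactants: 17 acetate
Product: 19 bridged lactone with C10–OSiMe3 (3-oxabicyclo[4.2.1]non-7-en-4-one core), via lithium aldolate 18 (not isolated)
Conditions: LDA (1.1 equiv), THF, −78 °C; TMSCl (3 equiv), −78 → −20 °C
Reagents that add atoms: chlorotrimethylsilane, C[Si](C)(C)Cl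
Why: Intramolecular ester-enolate aldol in the sense of a Stork–Danheiser 1,2-addition to the vinylogous-ester carbonyl C10, in which the acetate CH3 is the only acidic site, the tether forces C9 onto the ring-C face that carries C1 (this sets the temporary C10 centre), and the adduct cannot collapse to the enone because C10=C14 would be a bridgehead alkene in a bicyclo[4.2.1] frame.

**Step 16**
Reactants: 19 bridged lactone
Product: 20 (Z)-4-ethylidene bridged enol ether (CH3 cis to the ring oxygen)
Conditions: CH3CHBr2, TiCl4, Zn, TMEDA, PbCl2 (cat.), THF, 25 °C; aq K2CO3/Et3N, basic alumina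
Reagents that add atoms: 1,1-dibromoethane, CC(Br)Br
Why: Takai–Utimoto alkylidenation converts ester and lactone carbonyls into Z-enol ethers, because in the oxatitanacycle the methyl group avoids the acyl-side substituent (here the neopentyl-like C9H2–C10), and no ketone is present since C13 is an enol ether and C10 a silyl ether.

**Step 17**
Reactants: 20 allyl vinyl ether
Product: 21 nine-membered C8 ketone (bicyclo[6.2.1] core, 6S,7R, C12 cis to C6 on C1=C2)
Conditions: toluene (0.01 M), trace Et3N, base-washed sealed tube, 170 °C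
Reagents that add atoms: none
Why: Thermal [3,3]-sigmatropic (Claisen) rearrangement of the only allyl vinyl ether in 20, C6=C2–C1–O–C8=C7: C6–C7 forms while C1–O breaks, C2=C6 moves to C1=C2, and the tether oxygen becomes the C8 carbonyl oxygen (later the C8 hydroxyl). The closest known reaction type is the Claisen ring expansion of 2-alkylidene cyclic ethers that bear an alkenyl group at the other α-carbon, made from lactones by titanium alkylidenation (five→seven and six→eight membered rings). Mode of closure: the nine-membered carbocycle (C1, C2, C6–C12) is closed by a two-atom ring expansion of the seven-membered ether through a six-centre chair, bicyclo[4.2.1] going to bicyclo[6.2.1], so no medium-ring entropy has to be paid. The short C12–C11–C10–C9 link can bridge C1 and C8 only if C12 is pseudo-axial on the chair, which fixes C12 cis to C6 on the new C1=C2 bond; bonding is suprafacial on the allyl unit, so C7 reaches C6 on the ring-A face that carries the (1S) C–O bond (the CH2OMe face, anti to the C3 silyloxy group) and gives 6S. In that chair the Z-ethylidene (CH3 cis to O) places the methyl group so that C7 becomes R. The step needs the exocyclic Z-enol ether to survive (acid-free vessel) and ring C to stay passive, which the sp3 C10 and the non-allylic enol methyl ether secure, while C=O formation and relief of the cramped bicyclo[4.2.1] ether supply the driving force.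

**Step 18**
Reactants: 21 ketone
Product: 22 (8S)-alcohol
Conditions: L-Selectride, THF, −78 °C; H2O
Reagents that add atoms: none
Why: Felkin–Anh reduction of the only ketone present (C13 is still masked), in which the bulky hydride attacks the peripheral face of the medium-ring carbonyl, anti to the ring bond C7–C6, which gives the anti C7-CH3/C8-OH relationship (8S).

**Step 19**
Reactants: 22 alcohol
Product: 24 brassicicene M, via pentaol enol ether 23 (not isolated)
Conditions: 48 % aq HF–MeCN 1:10, 0 °C → rt
Reagents that add atoms: water, O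
Why: Acidic fluoride removes the four silyl groups and the freed tertiary allylic C10 carbinol next to the enol ether undergoes the Stork–Danheiser transposition (loss of the C10 oxygen, water on C13, loss of methanol) to the enone C13(=O)–C14=C10, now allowed because that bond is trans only in a ten-membered ring; the mild acid spares the C3, C11 and C12 tertiary alcohols.

**Compound list**

1 | 5-methylhexan-3-one | CCC(=O)CC(C)C | starting material
2 | diethyl oxalate | CCOC(=O)C(=O)OCC | starting material
3 | 3-methyl-5-(propan-2-yl)cyclopentane-1,2,4-trione | CC1C(=O)C(=O)C(C(C)C)C1=O | intermediate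
4 | (2R)-2,4-dihydroxy-2-methyl-5-(propan-2-yl)cyclopent-4-ene-1,3-dione | O=C1C(O)=C(C(C)C)C(=O)[C@@]1(C)O | intermediate
5 | (2R)-2-hydroxy-4-methoxy-2-methyl-5-(propan-2-yl)cyclopent-4-ene-1,3-dione | O=C1C(OC)=C(C(C)C)C(=O)[C@@]1(C)O | intermediate
6 | (4S,5S)-4-ethenyl-4,5-dihydroxy-3-methoxy-5-methyl-2-(propan-2-yl)cyclopent-2-en-1-one | C=C[C@@]1(O)C(OC)=C(C(C)C)C(=O)[C@@]1(C)O | intermediate
7 | bis(triethylsilyl) ether of 6 | C=C[C@@]1(O[Si](CC)(CC)CC)C(OC)=C(C(C)C)C(=O)[C@@]1(C)O[Si](CC)(CC)CC | intermediate
8 | C1 aldehyde of ring C | O=C[C@@]1(O[Si](CC)(CC)CC)C(OC)=C(C(C)C)C(=O)[C@@]1(C)O[Si](CC)(CC)CC | intermediate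
9 | cyclopent-1-en-1-ylmethanol | OCC1=CCCC1 | starting material
10 | [(1S,5S)-6-oxabicyclo[3.1.0]hexan-1-yl]methanol | OC[C@@]12CCC[C@@H]1O2 | intermediate
11 | (1S,5S)-1-(methoxymethyl)-6-oxabicyclo[3.1.0]hexane | COC[C@@]12CCC[C@@H]1O2 | intermediate
12 | (1S,2R)-1-(methoxymethyl)cyclopentane-1,2-diol | COC[C@@]1(O)CCC[C@H]1O | intermediate
13 | (2S)-2-hydroxy-2-(methoxymethyl)cyclopentan-1-one | COC[C@@]1(O)CCCC1=O | intermediate
14 | (2S)-2-(methoxymethyl)-2-(triethylsilyloxy)cyclopentan-1-one | COC[C@@]1(O[Si](CC)(CC)CC)CCCC1=O | intermediate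
15 | (5S)-5-(methoxymethyl)-5-(triethylsilyloxy)cyclopent-1-en-1-yl triflate | COC[C@@]1(O[Si](CC)(CC)CC)CCC=C1OS(=O)(=O)C(F)(F)F | intermediate
16 | (1S)-allylic alcohol joining rings A and C | COC[C@@]1(O[Si](CC)(CC)CC)CCC=C1[C@H](O)[C@@]2(O[Si](CC)(CC)CC)C(OC)=C(C(C)C)C(=O)[C@@]2(C)O[Si](CC)(CC)CC | intermediate
17 | C1 acetate of 16 | COC[C@@]1(O[Si](CC)(CC)CC)CCC=C1[C@H](OC(C)=O)[C@@]2(O[Si](CC)(CC)CC)C(OC)=C(C(C)C)C(=O)[C@@]2(C)O[Si](CC)(CC)CC | intermediate
18 | lithium C10 aldolate of the bridged lactone | COC[C@@]1(O[Si](CC)(CC)CC)CCC=C1[C@@H]2OC(=O)C[C@]3([O-])C(C(C)C)=C(OC)[C@@]2(O[Si](CC)(CC)CC)[C@]3(C)O[Si](CC)(CC)CC.[Li+] | intermediate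
19 | bridged lactone, C10–OSiMe3 | COC[C@@]1(O[Si](CC)(CC)CC)CCC=C1[C@@H]2OC(=O)C[C@]3(O[Si](C)(C)C)C(C(C)C)=C(OC)[C@@]2(O[Si](CC)(CC)CC)[C@]3(C)O[Si](CC)(CC)CC | intermediate
20 | (Z)-ethylidene bridged enol ether | COC[C@@]1(O[Si](CC)(CC)CC)CCC=C1[C@@H]2O/C(=C\C)C[C@]3(O[Si](C)(C)C)C(C(C)C)=C(OC)[C@@]2(O[Si](CC)(CC)CC)[C@]3(C)O[Si](CC)(CC)CC | intermediate
21 | nine-membered C8 ketone | COC[C@@]1(O[Si](CC)(CC)CC)CC[C@@H]2/C1=C\[C@@]1(O[Si](CC)(CC)CC)C(OC)=C(C(C)C)[C@@](O[Si](C)(C)C)(CC(=O)[C@@H]2C)[C@@]1(C)O[Si](CC)(CC)CC | intermediate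
22 | (8S)-alcohol | COC[C@@]1(O[Si](CC)(CC)CC)CC[C@@H]2/C1=C\[C@@]1(O[Si](CC)(CC)CC)C(OC)=C(C(C)C)[C@@](O[Si](C)(C)C)(C[C@H](O)[C@@H]2C)[C@@]1(C)O[Si](CC)(CC)CC | intermediate
23 | pentaol enol ether (desilylated Stork–Danheiser carbinol) | COC[C@@]1(O)CC[C@@H]2/C1=C\[C@@]1(O)C(OC)=C(C(C)C)[C@@](O)(C[C@H](O)[C@@H]2C)[C@@]1(C)O | intermediate
24 | brassicicene M | COC[C@@]1(O)CC[C@@H]2/C1=C\[C@@]1(O)C(=O)C(C(C)C)=C(C[C@H](O)[C@@H]2C)[C@@]1(C)O | target

**Totals**

Total step count: 19. Longest linear sequence: 13 (steps 1–6 or 7–12, then 13–19).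

**Steps most likely to fail**

Step 17. The compact chair may be too crowded in the bridged ether. The C11 silyloxy group points toward the four-atom bridge and the C13=C14 bridge lies next to C6. Migration of the exocyclic double bond into the ring, or decomposition, could therefore outrun the rearrangement.
Fallback, a stepwise ionic closure of the same bond, from 19 back to 21. Aminolysis of lactone 19 with Me(MeO)NH·HCl/Me3Al would open the bridge to the hydroxy Weinreb amide F1. EtMgBr would give the hydroxy ethyl ketone F2. ClCO2Me/pyridine/DMAP would give the allylic methyl carbonate F3. Kinetic deprotonation at the ethyl CH2 (LiHMDS, −78 °C; C9H2 is neopentyl-like), then Pd(PPh3)4 at high dilution, would close C6–C7 by an intramolecular Tsuji–Trost allylation. Ionisation and attack are both anti, so the ring-A face is the same as in the pericyclic route. Attack at C1 would build a bicyclo[4.2.1] ring between two quaternary carbons and is disfavoured. C7 would be equilibrated with DBU if needed, and the route is rejoined at 21.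

Step 15. The aldol is reversible and the carbonyl is deactivated and hindered. Retro-aldol on warming, slow addition, or an ester-enolate rearrangement of the allylic acetate could compete before the alkoxide is capped.
Fallback, a reductive closure held by chelation, from 16 back to 19. Bromoacetyl bromide/pyridine would give the bromoacetate F4. SmI2 (THF, −78 °C) would generate the samarium(III) enolate for an intramolecular Reformatsky-type addition to C10, giving the β-hydroxy lactone F5. TMSOTf/2,6-lutidine would then give 19.

Step 2. Oxidation could be unselective between C11 and C14, could go on to a second hydroxylation, or could show poor facial discrimination on this very acidic, weakly nucleophilic enol.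
Fallback, resolution instead of catalysis, from 3 back to 4. Dimethyldioxirane (acetone, 0 °C) would give the racemic hydroxy-trione enol F6. This strong vinylogous acid would be resolved by crystallisation of its salt with the matching enantiomer of 1-phenylethylamine, giving the amine salt F7. Acidification returns 4.

**Further compounds**

F1 | step 17 | hydroxy Weinreb amide from 19 | COC[C@@]1(O[Si](CC)(CC)CC)CCC=C1[C@H](O)[C@@]2(O[Si](CC)(CC)CC)C(OC)=C(C(C)C)[C@@](O[Si](C)(C)C)(CC(=O)N(C)OC)[C@@]2(C)O[Si](CC)(CC)CC
F2 | step 17 | hydroxy ethyl ketone | COC[C@@]1(O[Si](CC)(CC)CC)CCC=C1[C@H](O)[C@@]2(O[Si](CC)(CC)CC)C(OC)=C(C(C)C)[C@@](O[Si](C)(C)C)(CC(=O)CC)[C@@]2(C)O[Si](CC)(CC)CC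
F3 | step 17 | allylic methyl carbonate | COC[C@@]1(O[Si](CC)(CC)CC)CCC=C1[C@H](OC(=O)OC)[C@@]2(O[Si](CC)(CC)CC)C(OC)=C(C(C)C)[C@@](O[Si](C)(C)C)(CC(=O)CC)[C@@]2(C)O[Si](CC)(CC)CC
F4 | step 15 | C1 bromoacetate | COC[C@@]1(O[Si](CC)(CC)CC)CCC=C1[C@H](OC(=O)CBr)[C@@]2(O[Si](CC)(CC)CC)C(OC)=C(C(C)C)C(=O)[C@@]2(C)O[Si](CC)(CC)CC
F5 | step 15 | bridged β-hydroxy lactone | COC[C@@]1(O[Si](CC)(CC)CC)CCC=C1[C@@H]2OC(=O)C[C@]3(O)C(C(C)C)=C(OC)[C@@]2(O[Si](CC)(CC)CC)[C@]3(C)O[Si](CC)(CC)CC
F6 | step 2 | racemic 2,4-dihydroxy-2-methyl-5-(propan-2-yl)cyclopent-4-ene-1,3-dione | O=C1C(O)=C(C(C)C)C(=O)C1(C)O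
F7 | step 2 | 1-phenylethylammonium salt of (R)-4 (amine drawn without its configuration) | O=C1C([O-])=C(C(C)C)C(=O)[C@@]1(C)O.CC([NH3+])c1ccccc1
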